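**Plan**

- Retrosynthetic cuts: (a) the ketone bond between the exocyclic acyl carbon on C3 of the 4-hydroxy-5,6-dihydropyran-2-one ring and the neighbouring chain CH2; (b) the C(=CH2)–CH2 bond of the skipped diene; (c) the C2–allyl bond of the hydroxy acid; (d) the C3–C4 bond of the pyranone ring.
- Enabling feature: the acyl carbon hangs on ring C3 between the lactone C2=O and the C4 enol, so at the acid oxidation level it is one arm of a malonate and is delivered as a thioester by the ring closure itself. The chain end is an unbranched homoallylic CH2 whose C–Zn bond is neither allylic nor β-oxygenated. A thioester–alkylzinc ketone synthesis can therefore join the halves at the final oxidation level.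
- Forward order: Dieckmann closure gives the pyranone ring with its C3 thioester (C4 enol capped as a TIPS ether). The hydroxy acid is tied into a temporary six-membered di-tert-butylsilylene ring, the 1,4-diene is built by Ru-catalysed Alder-ene coupling, the halves are joined, and one HF step removes both silicon helpers.
- Stereochemistry: C4 from (S)-2-methylbutanoic acid; C3 by (R)-BINAP–Ru hydrogenation; C2 by chelate-controlled anti alkylation of the β-hydroxy ester dianion; ring C6 from methyl (R)-3-hydroxybutanoate; the E alkene from the Alder-ene step.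

Key step: step 12

Assumption: the target is handled as the C4-enol tautomer drawn; the keto/enol tautomers of the 3-acylpyran-2,4-dione unit are treated as one compound.

**Route**

Step 1
Reactants: 1 (2S)-2-methylbutanoic acid; 2 potassium methyl malonate
Product: 4 methyl (4S)-4-methyl-3-oxohexanoate, via acyl imidazolide 3 (not isolated)
Conditions: 1,1'-carbonyldiimidazole, THF, rt; then 2, MgCl2, THF, rt → 45 °C; aq. HCl work-up
Reagents that add atoms: 1,1'-carbonyldiimidazole, O=C(n1ccnc1)n1ccnc1 (imidazolyl group, carried only by intermediate 3)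
Why: Decarboxylative Claisen condensation: acyl imidazolide 3 C-acylates the magnesium enolate of the malonate half-ester and the adduct loses CO2 on acidification; the nearly neutral conditions should leave the α-stereocentre of 1 untouched.

Step 2
Reactants: 4 methyl (4S)-4-methyl-3-oxohexanoate
Product: 5 methyl (3S,4S)-3-hydroxy-4-methylhexanoate
Conditions: [RuCl2((R)-BINAP)] (0.5 mol%), H2 (50 bar), MeOH, 50 °C
Reagents that add atoms: none
Why: Noyori asymmetric hydrogenation of a β-keto ester: hydride is delivered within the ester-chelated divalent ruthenium complex, the (R)-BINAP ligand selecting the ketone face that gives the 3S carbinol (the spatial counterpart of (R)-3-hydroxybutanoate), while C4 should not be enolised under these conditions.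

Step 3
Reactants: 5 methyl (3S,4S)-3-hydroxy-4-methylhexanoate; 6 allyl bromide
Product: 8 methyl (2R,3R,4S)-3-hydroxy-4-methyl-2-(prop-2-en-1-yl)hexanoate, via dilithium alkoxide enolate 7 (not isolated)
Conditions: LDA (2.2 equiv), THF, −78 → −20 °C; 6, DMPU, −78 → −10 °C; AcOH quench
Reagents that add atoms: lithium diisopropylamide, [Li+].CC(C)[N-]C(C)C (lithium, carried only by intermediate 7)
Why: Fráter–Seebach alkylation: the lithium-bridged alkoxide enolate 7 is attacked by allyl bromide on the face opposite the C3 sec-butyl group, which sets C2 as R, anti to the C3 oxygen.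

Step 4
Reactants: 8 methyl (2R,3R,4S)-3-hydroxy-4-methyl-2-(prop-2-en-1-yl)hexanoate
Product: 9 (2R,3R,4S)-3-hydroxy-4-methyl-2-(prop-2-en-1-yl)hexanoic acid
Conditions: LiOH·H2O, THF/MeOH/H2O, 0 °C → rt; then aq. HCl to pH 2
Reagents that add atoms: lithium hydroxide, [Li+].[OH-]
Why: Saponification of the methyl ester, placed here because the alkene is still γ,δ to the carboxyl, so hydroxide cannot move it into conjugation or epimerise an allylic C2.

Step 5
Reactants: 9 (2R,3R,4S)-3-hydroxy-4-methyl-2-(prop-2-en-1-yl)hexanoic acid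
Product: 10 (5R,6R)-2,2-di-tert-butyl-6-[(2S)-butan-2-yl]-5-(prop-2-en-1-yl)-1,3,2-dioxasilinan-4-one
Conditions: tBu2Si(OTf)2, 2,6-lutidine, CH2Cl2, 0 °C
Reagents that add atoms: di-tert-butylsilyl bis(trifluoromethanesulfonate), CC(C)(C)[Si](OS(=O)(=O)C(F)(F)F)(OS(=O)(=O)C(F)(F)F)C(C)(C)C
Why: Silylene formation: the bis-triflate silylates the carboxyl and the C3 hydroxyl in turn and closes the six-membered 1,3,2-dioxasilinan-4-one, a known protection of β-hydroxy acids that removes both acidic protons without touching a stereocentre.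

Step 6
Reactants: 10 (5R,6R)-2,2-di-tert-butyl-6-[(2S)-butan-2-yl]-5-(prop-2-en-1-yl)-1,3,2-dioxasilinan-4-one; 11 but-3-yn-1-ol
Product: 12 (5R,6R)-2,2-di-tert-butyl-6-[(2S)-butan-2-yl]-5-[(1E)-6-hydroxy-4-methylidenehex-1-en-1-yl]-1,3,2-dioxasilinan-4-one
Conditions: [CpRu(MeCN)3]PF6 (10 mol%), acetone, rt
Reagents that add atoms: none
Why: Ruthenium-catalysed alkene–alkyne coupling of Alder-ene type: oxidative cyclisation on cationic CpRu joins the alkene terminus to the internal alkyne carbon (branched, 1,1-disubstituted alkene), and β-hydride elimination of the allylic hydrogen followed by reductive elimination leaves the new disubstituted alkene E; the hindered ring carbon next to the allylic CH2 should reinforce the branched preference.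

Step 7
Reactants: 12 (5R,6R)-2,2-di-tert-butyl-6-[(2S)-butan-2-yl]-5-[(1E)-6-hydroxy-4-methylidenehex-1-en-1-yl]-1,3,2-dioxasilinan-4-one
Product: 13 (5R,6R)-2,2-di-tert-butyl-6-[(2S)-butan-2-yl]-5-[(1E)-6-iodo-4-methylidenehex-1-en-1-yl]-1,3,2-dioxasilinan-4-one
Conditions: iodine, PPh3, imidazole, CH2Cl2, 0 °C → rt
Reagents that add atoms: iodine, [I][I]
Why: Appel-type iodination: the primary alcohol is activated as an alkoxyphosphonium ion and displaced by iodide in an SN2 step, conditions under which the acyloxysilane ring and the skipped diene should be inert.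

Step 8
Reactants: 14 Meldrum's acid; 15 ethanethiol
Product: 16 3-(ethylsulfanyl)-3-oxopropanoic acid
Conditions: MeCN, sealed tube, 80 °C
Reagents that add atoms: none
Why: Thiolysis of Meldrum's acid: the thiol opens the activated cyclic malonate at one carbonyl with loss of acetone, the standard entry to malonic acid half thioesters.

Step 9
Reactants: 16 3-(ethylsulfanyl)-3-oxopropanoic acid; 17 methyl (3R)-3-hydroxybutanoate
Product: 18 methyl (3R)-3-{[3-(ethylsulfanyl)-3-oxopropanoyl]oxy}butanoate
Conditions: N,N'-dicyclohexylcarbodiimide, DMAP (5 mol%), CH2Cl2, 0 °C → rt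
Reagents that add atoms: none
Why: Steglich esterification: the carbodiimide-activated half thioester acylates the secondary hydroxyl of 17 at oxygen, so the R centre is retained.

Step 10
Reactants: 18 methyl (3R)-3-{[3-(ethylsulfanyl)-3-oxopropanoyl]oxy}butanoate
Product: 19 S-ethyl (6R)-4-hydroxy-6-methyl-2-oxo-5,6-dihydro-2H-pyran-3-carbothioate
Conditions: KOtBu (2.2 equiv), THF, 0 °C → rt; then aq. HCl
Reagents that add atoms: none
Why: Dieckmann condensation: the malonate carbanion (the only readily formed enolate) attacks the methyl ester carbonyl in a 6-exo-trig closure that forms the C3–C4 bond of the pyranone ring, and deprotonation of the product to its stabilised enolate drives the step and shields the thioester from the methoxide set free.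

Step 11
Reactants: 19 S-ethyl (6R)-4-hydroxy-6-methyl-2-oxo-5,6-dihydro-2H-pyran-3-carbothioate
Product: 20 S-ethyl (6R)-6-methyl-2-oxo-4-{[tri(propan-2-yl)silyl]oxy}-5,6-dihydro-2H-pyran-3-carbothioate
Conditions: TIPSOTf, Et3N, CH2Cl2, −78 → 0 °C
Reagents that add atoms: triisopropylsilyl trifluoromethanesulfonate, CC(C)[Si](OS(=O)(=O)C(F)(F)F)(C(C)C)C(C)C
Why: O-silylation of the vinylogous acid at the C4 oxygen with the silyl triflate and an amine base, which removes the acidic enol proton and leaves a neutral thioester.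

Step 12
Reactants: 13 (5R,6R)-2,2-di-tert-butyl-6-[(2S)-butan-2-yl]-5-[(1E)-6-iodo-4-methylidenehex-1-en-1-yl]-1,3,2-dioxasilinan-4-one; 20 S-ethyl (6R)-6-methyl-2-oxo-4-{[tri(propan-2-yl)silyl]oxy}-5,6-dihydro-2H-pyran-3-carbothioate
Product: 22 (6R)-3-{(6E)-7-[(5R,6R)-2,2-di-tert-butyl-6-[(2S)-butan-2-yl]-4-oxo-1,3,2-dioxasilinan-5-yl]-4-methylidenehept-6-enoyl}-6-methyl-4-{[tri(propan-2-yl)silyl]oxy}-5,6-dihydro-2H-pyran-2-one, via alkylzinc iodide 21 (not isolated)
Conditions: Zn dust (activated with BrCH2CH2Br and TMSCl), LiCl, THF, 30 °C; then 20 (1.3 equiv), PdCl2(PPh3)2 (5 mol%), toluene, rt; pH 7 buffer work-up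
Reagents that add atoms: zinc, [Zn] (carried only by intermediate 21)
Why: Fukuyama coupling: zerovalent palladium (formed from PdCl2(PPh3)2 by the zinc reagent) inserts into the C(acyl)–S bond of thioester 20, the primary alkyl group of 21 passes from zinc to palladium while the thiolate leaves on zinc, and reductive elimination from the acyl(alkyl)palladium gives the ketone, so the bond between the exocyclic acyl carbon on ring C3 and the chain CH2 is made at the final oxidation level. The closest known reaction type is the palladium-catalysed ketone synthesis from thioesters and alkylzinc iodides, which is known to tolerate esters, lactones, silyl ethers and alkenes. No ring is closed and no stereocentre is created; the four existing stereocentres are remote from the reacting carbons and the weakly basic zinc reagent should not deprotonate the allylic ring C–H next to the silylene carbonyl. The step needs chemoselectivity for the thioester over the lactone and acyloxysilane carbonyls, which the much weaker C–S bond secures, and it needs the zinc reagent to survive, which the TIPS cap on the C4 enol oxygen of 20 and the silylene ring on the hydroxy acid secure by removing every acidic O–H. Because the zinc-bearing carbon is homoallylic and unbranched there is no allylic transposition, and reductive elimination from the acylpalladium should outrun β-hydride elimination, so the skipped diene stays in place.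

Step 13
Reactants: 22 (6R)-3-{(6E)-7-[(5R,6R)-2,2-di-tert-butyl-6-[(2S)-butan-2-yl]-4-oxo-1,3,2-dioxasilinan-5-yl]-4-methylidenehept-6-enoyl}-6-methyl-4-{[tri(propan-2-yl)silyl]oxy}-5,6-dihydro-2H-pyran-2-one
Product: 23 (2R,3R,4S)-3-hydroxy-2-{(1E)-7-[(6R)-4-hydroxy-6-methyl-2-oxo-5,6-dihydro-2H-pyran-3-yl]-4-methylidene-7-oxohept-1-en-1-yl}-4-methylhexanoic acid (target)
Conditions: HF·pyridine, pyridine, THF, 0 °C → rt
Reagents that add atoms: none
Why: Fluoride-driven cleavage of the Si–O bonds of the enol silyl ether and of the silylene ring by buffered HF·pyridine, a weakly acidic medium that should neither epimerise the allylic C2 nor move the alkenes, unveils the enol, the C3 hydroxyl and the carboxylic acid at once.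

**Compound list**

1 | (2S)-2-methylbutanoic acid | CC[C@H](C)C(=O)O | starting material
2 | potassium methyl malonate (potassium 3-methoxy-3-oxopropanoate) | COC(=O)CC(=O)[O-].[K+] | starting material
3 | (2S)-1-(1H-imidazol-1-yl)-2-methylbutan-1-one | CC[C@H](C)C(=O)n1ccnc1 | intermediate
4 | methyl (4S)-4-methyl-3-oxohexanoate | CC[C@H](C)C(=O)CC(=O)OC | intermediate
5 | methyl (3S,4S)-3-hydroxy-4-methylhexanoate | COC(=O)C[C@H](O)[C@@H](C)CC | intermediate
6 | allyl bromide (3-bromoprop-1-ene) | C=CCBr | starting material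
7 | dilithium alkoxide enolate of 5 (enolate oxygen cis to C3; C3 and C4 configured as in 5) | [Li+].[Li+].CO/C([O-])=C/[C@H]([O-])[C@@H](C)CC | intermediate
8 | methyl (2R,3R,4S)-3-hydroxy-4-methyl-2-(prop-2-en-1-yl)hexanoate | COC(=O)[C@H](CC=C)[C@H](O)[C@@H](C)CC | intermediate
9 | (2R,3R,4S)-3-hydroxy-4-methyl-2-(prop-2-en-1-yl)hexanoic acid | OC(=O)[C@H](CC=C)[C@H](O)[C@@H](C)CC | intermediate
10 | (5R,6R)-2,2-di-tert-butyl-6-[(2S)-butan-2-yl]-5-(prop-2-en-1-yl)-1,3,2-dioxasilinan-4-one | C=CC[C@H]1C(=O)O[Si](C(C)(C)C)(C(C)(C)C)O[C@@H]1[C@@H](C)CC | intermediate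
11 | but-3-yn-1-ol | C#CCCO | starting material
12 | (5R,6R)-2,2-di-tert-butyl-6-[(2S)-butan-2-yl]-5-[(1E)-6-hydroxy-4-methylidenehex-1-en-1-yl]-1,3,2-dioxasilinan-4-one | C=C(CCO)C/C=C/[C@H]1C(=O)O[Si](C(C)(C)C)(C(C)(C)C)O[C@@H]1[C@@H](C)CC | intermediate
13 | (5R,6R)-2,2-di-tert-butyl-6-[(2S)-butan-2-yl]-5-[(1E)-6-iodo-4-methylidenehex-1-en-1-yl]-1,3,2-dioxasilinan-4-one | C=C(CCI)C/C=C/[C@H]1C(=O)O[Si](C(C)(C)C)(C(C)(C)C)O[C@@H]1[C@@H](C)CC | intermediate
14 | Meldrum's acid (2,2-dimethyl-1,3-dioxane-4,6-dione) | CC1(C)OC(=O)CC(=O)O1 | starting material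
15 | ethanethiol | CCS | starting material
16 | 3-(ethylsulfanyl)-3-oxopropanoic acid | CCSC(=O)CC(=O)O | intermediate
17 | methyl (3R)-3-hydroxybutanoate | C[C@@H](O)CC(=O)OC | starting material
18 | methyl (3R)-3-{[3-(ethylsulfanyl)-3-oxopropanoyl]oxy}butanoate | CCSC(=O)CC(=O)O[C@H](C)CC(=O)OC | intermediate
19 | S-ethyl (6R)-4-hydroxy-6-methyl-2-oxo-5,6-dihydro-2H-pyran-3-carbothioate | CCSC(=O)C1=C(O)C[C@@H](C)OC1=O | intermediate
20 | S-ethyl (6R)-6-methyl-2-oxo-4-{[tri(propan-2-yl)silyl]oxy}-5,6-dihydro-2H-pyran-3-carbothioate | CCSC(=O)C1=C(O[Si](C(C)C)(C(C)C)C(C)C)C[C@@H](C)OC1=O | intermediate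
21 | [(5E)-6-{(5R,6R)-2,2-di-tert-butyl-6-[(2S)-butan-2-yl]-4-oxo-1,3,2-dioxasilinan-5-yl}-3-methylidenehex-5-en-1-yl](iodo)zinc | C=C(CC[Zn]I)C/C=C/[C@H]1C(=O)O[Si](C(C)(C)C)(C(C)(C)C)O[C@@H]1[C@@H](C)CC | intermediate
22 | (6R)-3-{(6E)-7-[(5R,6R)-2,2-di-tert-butyl-6-[(2S)-butan-2-yl]-4-oxo-1,3,2-dioxasilinan-5-yl]-4-methylidenehept-6-enoyl}-6-methyl-4-{[tri(propan-2-yl)silyl]oxy}-5,6-dihydro-2H-pyran-2-one | C=C(C/C=C/[C@H]1C(=O)O[Si](C(C)(C)C)(C(C)(C)C)O[C@@H]1[C@@H](C)CC)CCC(=O)C1=C(O[Si](C(C)C)(C(C)C)C(C)C)C[C@@H](C)OC1=O | intermediate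
23 | (2R,3R,4S)-3-hydroxy-2-{(1E)-7-[(6R)-4-hydroxy-6-methyl-2-oxo-5,6-dihydro-2H-pyran-3-yl]-4-methylidene-7-oxohept-1-en-1-yl}-4-methylhexanoic acid | C=C(C/C=C/[C@@H](C(=O)O)[C@H](O)[C@@H](C)CC)CCC(=O)C1=C(O)C[C@@H](C)OC1=O | target

**Step count and risks**

Total steps: 13. Longest linear sequence: 9 steps (steps 1–7, 12, 13); the ring branch (steps 8–11) joins at step 12.

Steps most likely to fail:

1. Step 12. The enol silyl group of 20 may be lost to iodide or zinc salts, after which the freed acidic enol protonates the alkylzinc; oxidative addition into the electron-rich vinylogous thioester may also be slow. Fallback (the acyl group is instead attached at ring C3 by O-acylation and acyl migration): setting out from 10, the Alder-ene coupling of step 6 is run with pent-4-ynoic acid in place of 11 and should give (6E)-7-[(5R,6R)-2,2-di-tert-butyl-6-[(2S)-butan-2-yl]-4-oxo-1,3,2-dioxasilinan-5-yl]-4-methylidenehept-6-enoic acid F1. In parallel, 17 is treated with the lithium enolate of tert-butyl acetate (LDA, THF, −78 °C) to give tert-butyl (5R)-5-hydroxy-3-oxohexanoate F2, which TFA in CH2Cl2 lactonises to (6R)-4-hydroxy-6-methyl-5,6-dihydro-2H-pyran-2-one F3. N,N'-Dicyclohexylcarbodiimide and catalytic DMAP join F1 and F3 to the enol ester (6R)-6-methyl-2-oxo-5,6-dihydro-2H-pyran-4-yl (6E)-7-[(5R,6R)-2,2-di-tert-butyl-6-[(2S)-butan-2-yl]-4-oxo-1,3,2-dioxasilinan-5-yl]-4-methylidenehept-6-enoate F4. Further DMAP (toluene, 50 °C) should move the acyl group from O4 to C3 and give the silylene-protected 3-acyl-4-hydroxypyranone F5. HF·pyridine as in step 13 then removes the silylene, and the fallback rejoins the route at 23.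

2. Step 6. The ruthenacycle may form with the opposite regiochemistry (linear 1,4-diene), and the new alkene may migrate into conjugation with the silylene carbonyl. Fallback (alkene transposition by C–H oxidation, then allyl–vinyl cross-coupling): setting out from 10, sulfoxide-promoted allylic C–H acetoxylation (Pd(OAc)2, 1,4-benzoquinone, DMSO/AcOH, 40 °C) should give the linear allylic acetate (2E)-3-[(5R,6R)-2,2-di-tert-butyl-6-[(2S)-butan-2-yl]-4-oxo-1,3,2-dioxasilinan-5-yl]prop-2-en-1-yl acetate F6. Separately, 11 is hydrostannylated at the internal carbon (Bu3SnH, Mo(CO)3(CNtBu)3 cat., THF) to 3-(tributylstannyl)but-3-en-1-ol F7. Stille coupling of F6 with F7 (Pd2(dba)3, LiCl, DMF, rt → 50 °C) joins the allyl terminus to the stannylated carbon and rejoins the route at 12.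

3. Step 10. The malonyloxy group may be lost by E1cB elimination from the butanoate ester enolate (crotonate formation), and liberated methoxide may scramble the thioester. Fallback (ring closure without a thioester present, thiol introduced afterwards): setting out from 17, acylation with methyl malonyl chloride (pyridine, CH2Cl2, 0 °C) gives methyl (3R)-3-[(3-methoxy-3-oxopropanoyl)oxy]butanoate F8. NaOMe in MeOH closes it (methoxide exchange is now degenerate) to methyl (6R)-4-hydroxy-6-methyl-2-oxo-5,6-dihydro-2H-pyran-3-carboxylate F9. Heating F9 with 15 in toluene (sealed tube, 110 °C) should exchange methanol for the thiol through the α-oxoketene and rejoin the route at 19.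

**Further compounds**

F1 | step 12 | (6E)-7-[(5R,6R)-2,2-di-tert-butyl-6-[(2S)-butan-2-yl]-4-oxo-1,3,2-dioxasilinan-5-yl]-4-methylidenehept-6-enoic acid | C=C(CCC(=O)O)C/C=C/[C@H]1C(=O)O[Si](C(C)(C)C)(C(C)(C)C)O[C@@H]1[C@@H](C)CC
F2 | step 12 | tert-butyl (5R)-5-hydroxy-3-oxohexanoate | C[C@@H](O)CC(=O)CC(=O)OC(C)(C)C
F3 | step 12 | (6R)-4-hydroxy-6-methyl-5,6-dihydro-2H-pyran-2-one | C[C@@H]1CC(O)=CC(=O)O1
F4 | step 12 | (6R)-6-methyl-2-oxo-5,6-dihydro-2H-pyran-4-yl (6E)-7-[(5R,6R)-2,2-di-tert-butyl-6-[(2S)-butan-2-yl]-4-oxo-1,3,2-dioxasilinan-5-yl]-4-methylidenehept-6-enoate | C=C(CCC(=O)OC1=CC(=O)O[C@H](C)C1)C/C=C/[C@H]2C(=O)O[Si](C(C)(C)C)(C(C)(C)C)O[C@@H]2[C@@H](C)CC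
F5 | step 12 | (6R)-3-{(6E)-7-[(5R,6R)-2,2-di-tert-butyl-6-[(2S)-butan-2-yl]-4-oxo-1,3,2-dioxasilinan-5-yl]-4-methylidenehept-6-enoyl}-4-hydroxy-6-methyl-5,6-dihydro-2H-pyran-2-one | C=C(CCC(=O)C1=C(O)C[C@@H](C)OC1=O)C/C=C/[C@H]2C(=O)O[Si](C(C)(C)C)(C(C)(C)C)O[C@@H]2[C@@H](C)CC
F6 | step 6 | (2E)-3-[(5R,6R)-2,2-di-tert-butyl-6-[(2S)-butan-2-yl]-4-oxo-1,3,2-dioxasilinan-5-yl]prop-2-en-1-yl acetate | CC(=O)OC/C=C/[C@H]1C(=O)O[Si](C(C)(C)C)(C(C)(C)C)O[C@@H]1[C@@H](C)CC
F7 | step 6 | 3-(tributylstannyl)but-3-en-1-ol | C=C(CCO)[Sn](CCCC)(CCCC)CCCC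
F8 | step 10 | methyl (3R)-3-[(3-methoxy-3-oxopropanoyl)oxy]butanoate | COC(=O)CC(=O)O[C@H](C)CC(=O)OC
F9 | step 10 | methyl (6R)-4-hydroxy-6-methyl-2-oxo-5,6-dihydro-2H-pyran-3-carboxylate | COC(=O)C1=C(O)C[C@@H](C)OC1=O
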